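Abbreviations: TBS = tert-butyldimethylsilyl; MOM = methoxymethyl; IDPi = BINOL-derived imidodiphosphorimidate Brønsted acid. Benzofuran numbering is used throughout (O1, C2, C3, C3a, C4–C7, C7a). Ring A is the guaiacyl group on C2, ring B the 3,5-dioxygenated phenyl on C3, ring C the benzo ring C3a–C7a, and ring D the guaiacyl group of the styryl unit.

## The problem

Bisisorhapontigenin B (19) is a trans-2,3-diaryl-2,3-dihydrobenzofuran with ring A on C2, ring B on C3, a free OH on C4 and an (E)-2-guaiacylvinyl group (ring D) on C6. The first obstacle is connectivity. C3 is bonded to C3a, which lies between the oxygen-bearing carbons C4 and C7a and para to the styryl group; this is the most crowded position of a 5-styrylresorcinol and not the one that oxidative or Friedel–Crafts couplings choose. The second obstacle is the pair of adjacent benzylic stereocentres (2S,3S), with no carbonyl group or heteroatom handle nearby and with two aryl groups on C3 that differ only in substitution pattern. The two centres are unequal: O1–C2 is a 4-hydroxybenzyl aryl ether that ionises reversibly to a p-quinone methide, so C2 is labile and settles trans to C3, whereas C3 is lost only by removal of H3, so absolute control must be exerted at C3. The end game is limited by five free phenols, by two aryl methyl ethers that must stay (no methyl protecting groups, no BBr3), and by an electron-rich stilbene (no hydrogenolysis, strong oxidant or hot acid). The feature that makes the key step possible is this: when O1–C2 is opened and H3 removed, both stereocentres vanish and ring C becomes a 2-substituted resorcinol symmetric about the C3a···C6 axis, so the oxygens on C4 and C7a are interchanged by rotation about C3–C3a and either one closes to the same ring, while the para oxygen of ring A steers a proton to C3 and makes C2 the electrophile. A second regularity helps the run-up: C2 with ring A and the outer styryl carbon with ring D are the same guaiacyl–CH unit, each bonded to a carbon attached to ring C (C3 on C3a, Cα on C6).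

## Retrosynthesis

**19 ⇒ 18.** The four O–Si bonds on rings A, B and D are cut. Silyl ethers leave with buffered fluoride, which spares the methyl ethers, the stilbene and O1–C2; benzyl or methyl ethers would not allow this. The skeleton of 18 is no simpler, but 18 is lipophilic, and the key step needs that (apolar solvent, tight ion pair). The forward reaction must desilylate without letting a ring-A phenoxide expel O1.

**18 ⇒ 16 (key disconnection).** O1–C2 and C3–H are cut together.
- The neighbouring cuts are worse. C2–C3 or C3–C3a each leave a precursor that is still chiral, or that has two different ring-C oxygens or an open regiochemical question. Cutting O1–C2 alone leaves C3 to be made separately.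
- Removing H3 as well gives triarylethylene 16, an isomer of 18, so the forward step needs no redox change and gives no by-product.
- Both stereocentres and the heterocycle disappear, ring C regains its twofold symmetry, and the alkene geometry does not matter.
- The forward reaction asks a chiral Brønsted acid to put a proton on one face of C3 (cation 17). Ring closure and the trans relationship then follow from the substrate.

**16 ⇒ 14 (through 15).** Only the two ring-C oxygens are masked, as MOM ethers. They are needed as directing groups further back and must be distinguishable from the silyl ethers. The forward step must remove them without any free protic acid, since acid would close 16 to the racemate. Silyl triflate with 2,2′-bipyridyl, followed by buffered hydrolysis of the bis-TMS ether 15, meets this demand.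

**14 ⇒ 13 ⇒ 7 + two equivalents of 12 (from 11).** Both C=C bonds (C2=C3 and the styryl bond) are cut at once.
- Each is a guaiacyl–CH= unit on a carbon attached to ring C, so one benzylic Grignard reagent 12 can add to the aldehyde and the ketone of 7, and one dehydration of diol 13 gives both alkenes.
- A Wittig-type olefination would fail at the di-ortho-substituted diaryl ketone.
- A cross-coupling route would need a stereodefined vinyl partner, which is wasted effort when the geometry is irrelevant.
- A Heck reaction for the styryl group would need an extra halogen handle and an extra step.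
- Compound 7 holds only rings B and C.

**7 ⇒ 6 ⇒ 2 + 4 (through 5).** The C3–C3a bond is cut. Directed ortho-metalation places lithium only between the two OMOM groups of 2, which is exactly the position electrophilic chemistry avoids. The free CH2OH of 2 travels as its alkoxide in 5 and is oxidised to the aldehyde in the same operation that turns the carbinol of 6 into the ketone, so the C6 handle costs no step. Rings B and C both come from the cheap 3,5-dioxygenated C6–C1 series.

**2, 4, 11 ⇒ 1, 3, 8.** Only protecting-group and functional-group steps remain: 1 → 2, 3 → 4, and vanillin 8 → 9 → 10 → 11.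

## Roads not taken

**Alternative 1:** the most obvious cut is C3–C3a and O1–C2 together, back to two molecules of isorhapontigenin (A1).
- Forward key step: one-electron oxidation of A1 (iron(III), silver(I) or a peroxidase), bond formation between the olefinic carbon next to the resorcinol ring of one unit and the carbon between the two OH groups of the other, then closure of quinone methide A2.
- The spin of the radical lies on the phenol oxygen, its free ortho carbon, the ipso carbon and the olefinic carbon, so radical–radical pairings at these sites dominate.
- The resorcinol ring carries no spin (its OH groups are meta to the vinyl group). It has to react as a closed-shell arene at its most hindered position, in competition with the freer positions next to the vinyl group.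
- Nothing chiral is present, so A2 is racemic, and the product is as oxidisable as A1.
- The route is one step long but controls neither regiochemistry, nor absolute configuration, nor over-oxidation. The chosen plan fixes the first by metalation and the second by catalysis, and it involves no oxidant.

**Alternative 2:** cut C2–C3. The forward key step is an intramolecular C–H insertion of a rhodium donor/donor carbene, generated from diaryldiazomethane A3, into the OCH2 group of a guaiacylmethyl ether.
- This is the standard enantioselective entry to such rings, but it discards the symmetry of ring C: one oxygen must carry the guaiacylmethyl group and the other a different mask, which needs a statistical monoalkylation.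
- The hydrazone and diazo group must be made at a di-ortho-substituted diaryl ketone.
- The carbene would cyclopropanate a styryl group, so C6 must carry a halogen and the stilbene needs a later coupling.
- The usual kinetic preference of such insertions for the cis relationship would call for an epimerisation at C2.
- The chosen plan needs none of these corrections and carries the stilbene through the key step.

**Alternative 3:** cut C2–H and C3–H. The forward key step is asymmetric hydrogenation (dearomatisation) of the flat 2,3-diarylbenzofuran A4 to the cis-dihydrobenzofuran A5, followed by acid epimerisation at C2.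
- Hydrogenation cannot coexist with the C6 styryl alkene, so again a halogen handle and a late coupling are needed.
- The tetrasubstituted, doubly arylated C2=C3 bond next to the C4 oxygen is a very hindered substrate, no closer to known catalysis than the chosen step.
- A4 lies one oxidation level too high, so the route spends steps on building aromaticity only to remove it.
- Syn addition gives the wrong diastereomer first.
- The chosen cycloisomerisation is redox-neutral, gives trans directly and tolerates the stilbene.

Key step: step 11

Assumption: the sense of induction of the chiral acid cannot be derived from the structure. "IDPi" stands for the catalyst enantiomer that delivers 3S; the first run shows which one this is.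

Remark: the triaryl alkene of 14, 15 and 16 is used as an E/Z mixture, so its geometry is left open in the SMILES.

## Route

Step 1
Reactants: 1 3,5-dihydroxybenzyl alcohol
Product: 2 [3,5-bis(methoxymethoxy)phenyl]methanol
Conditions: NaH (2.05 equiv), MOMCl (2.1 equiv), THF/DMF, 0 °C
Reagents that add atoms: chloromethyl methyl ether (MOMCl), COCCl
Why: Williamson-type O-alkylation of the two phenoxides; two equivalents of base deprotonate only the phenols, which are far more acidic than the benzylic alcohol, so the CH2OH stays free as the latent aldehyde. The MOM groups are the directing groups of step 3.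

Step 2
Reactants: 3 3,5-dihydroxybenzaldehyde
Product: 4 3,5-bis(tert-butyldimethylsilyloxy)benzaldehyde
Conditions: TBSCl (2.3 equiv), imidazole, DMF, rt
Reagents that add atoms: tert-butyldimethylsilyl chloride (TBSCl), CC(C)(C)[Si](C)(C)Cl
Why: Standard imidazole-promoted silylation of phenols. Aryl TBS ethers survive organometallic reagents, IBX, the Burgess reagent and catalytic acid in apolar media, and they leave with fluoride, so no aryl methyl ether is ever at risk.

Step 3
Reactants: 2 [3,5-bis(methoxymethoxy)phenyl]methanol; 4 3,5-bis(tert-butyldimethylsilyloxy)benzaldehyde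
Product: 6 [3,5-bis(tert-butyldimethylsilyloxy)phenyl][4-(hydroxymethyl)-2,6-bis(methoxymethoxy)phenyl]methanol (racemic), via C4-lithiated lithium alkoxide 5 (not isolated)
Conditions: n-BuLi (2.3 equiv), TMEDA, THF, 0 °C to rt; then 4, −78 to 0 °C; aq NH4Cl
Reagents that add atoms: none
Why: Directed ortho-metalation: after alkoxide formation the second equivalent of n-BuLi removes the proton between the two cooperating OMOM groups (the future C3a), and 1,2-addition of the aryllithium to 4 makes the C3–C3a bond. The new carbinol centre is racemic and is erased in step 4.

Step 4
Reactants: 6 [3,5-bis(tert-butyldimethylsilyloxy)phenyl][4-(hydroxymethyl)-2,6-bis(methoxymethoxy)phenyl]methanol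
Product: 7 4-[3,5-bis(tert-butyldimethylsilyloxy)benzoyl]-3,5-bis(methoxymethoxy)benzaldehyde
Conditions: IBX (3 equiv), EtOAc, 75 °C
Reagents that add atoms: none
Why: IBX oxidation of a primary benzylic and a doubly benzylic secondary alcohol in one operation; it stops at the aldehyde and ketone and leaves MOM and TBS ethers untouched.

Step 5
Reactants: 8 vanillin
Product: 9 4-(tert-butyldimethylsilyloxy)-3-methoxybenzaldehyde
Conditions: TBSCl, imidazole, CH2Cl2, rt
Reagents that add atoms: tert-butyldimethylsilyl chloride (TBSCl), CC(C)(C)[Si](C)(C)Cl
Why: Standard phenol silylation; the same mask as on ring B, so that one fluoride step ends the synthesis.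

Step 6
Reactants: 9 4-(tert-butyldimethylsilyloxy)-3-methoxybenzaldehyde
Product: 10 [4-(tert-butyldimethylsilyloxy)-3-methoxyphenyl]methanol
Conditions: NaBH4, MeOH, 0 °C
Reagents that add atoms: none
Why: Borohydride reduction of an aromatic aldehyde; short reaction time at 0 °C keeps the aryl silyl ether intact.

Step 7
Reactants: 10 [4-(tert-butyldimethylsilyloxy)-3-methoxyphenyl]methanol
Product: 11 4-(tert-butyldimethylsilyloxy)-3-methoxybenzyl chloride
Conditions: MsCl, Et3N, CH2Cl2, 0 °C to rt
Reagents that add atoms: methanesulfonyl chloride (source of Cl), CS(=O)(=O)Cl
Why: Mesylation of an electron-rich benzylic alcohol followed by in situ displacement by chloride; the amine-buffered medium spares the silyl ether.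

Step 8
Reactants: 11 4-(tert-butyldimethylsilyloxy)-3-methoxybenzyl chloride; 7 4-[3,5-bis(tert-butyldimethylsilyloxy)benzoyl]-3,5-bis(methoxymethoxy)benzaldehyde
Product: 13 1-[3,5-bis(TBSO)phenyl]-2-[4-(TBSO)-3-methoxyphenyl]-1-{4-[1-hydroxy-2-(4-(TBSO)-3-methoxyphenyl)ethyl]-2,6-bis(methoxymethoxy)phenyl}ethan-1-ol (mixture of diastereomers), via benzylic Grignard reagent 12 (not isolated)
Conditions: 11 (3.5 equiv), Mg turnings, THF, 0 °C (slow addition); then 7, LaCl3·2LiCl (30 mol %), −20 °C to rt; aq NH4Cl
Reagents that add atoms: none
Why: Two-directional Grignard 1,2-addition: the same benzylic nucleophile adds to the aldehyde and to the non-enolisable diaryl ketone, where chelation by the ortho OMOM oxygens and the lanthanum Lewis acid offset the hindrance. Both new carbinol centres are erased in step 9, so the mixture is used as such.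

Step 9
Reactants: 13 the diol of step 8
Product: 14 2-{1-[3,5-bis(TBSO)phenyl]-2-[4-(TBSO)-3-methoxyphenyl]ethenyl}-5-{(E)-2-[4-(TBSO)-3-methoxyphenyl]ethenyl}-1,3-bis(methoxymethoxy)benzene (E/Z mixture at the triaryl alkene)
Conditions: Burgess reagent (3 equiv), toluene, 60 °C
Reagents that add atoms: none
Why: Burgess dehydration under neutral conditions (syn elimination of the secondary sulfamate, ionisation and proton loss at the tertiary site); each alcohol has β-hydrogens on one side only, so no regiochemical choice arises. The disubstituted alkene should form as the E isomer through the transition state with the aryl groups apart, and the geometry of the triaryl alkene is irrelevant for step 11.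

Step 10
Reactants: 14 the bis-MOM ether of step 9
Product: 16 2-{1-[3,5-bis(TBSO)phenyl]-2-[4-(TBSO)-3-methoxyphenyl]ethenyl}-5-{(E)-2-[4-(TBSO)-3-methoxyphenyl]ethenyl}benzene-1,3-diol (E/Z mixture at the triaryl alkene), via bis(trimethylsilyl) ether 15 (not isolated)
Conditions: TMSOTf (5 equiv), 2,2′-bipyridyl (7 equiv), CH2Cl2, 0 °C; then aq NaHCO3/MeOH, 0 °C; Et3N-deactivated silica
Reagents that add atoms: none
Why: Silyl triflate/2,2′-bipyridyl cleavage of aromatic MOM ethers: the acetal is silylated, bipyridyl takes up the methoxymethyl cation, and the aryl TMS ethers 15 are hydrolysed in bicarbonate-buffered methanol. No free protic acid is ever present, which matters because acid would close 16 to the racemate; aryl TBS ethers are not affected.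

Step 11
Reactants: 16 the resorcinol of step 10
Product: 18 (2S,3S)-3-[3,5-bis(TBSO)phenyl]-2-[4-(TBSO)-3-methoxyphenyl]-6-{(E)-2-[4-(TBSO)-3-methoxyphenyl]ethenyl}-2,3-dihydro-1-benzofuran-4-ol, via ring-A-stabilised (S)-benzylic cation 17 (not isolated)
Conditions: IDPi (enantiomer selected for 3S, N-triflyl, 3,3′-aryl groups to be screened, 5 mol %), toluene (0.005 M), 4 Å MS, −40 °C, Ar, dark; quench Et3N
Reagents that add atoms: none
Why: Proposed new method: the confined chiral Brønsted acid transfers its proton to C3 of the triaryl alkene of 16, the carbon β to the para-oxygenated ring A, which gives the ring-A-stabilised benzylic cation 17 (an O-silylated p-quinone methide) as a contact ion pair with the chiral anion, and a phenol oxygen of ring C then captures C2 and returns the proton. The closest known reaction types are the asymmetric intramolecular hydroalkoxylation of alkenes with confined imidodiphosphorimidate acids, the chiral-acid protonation of hydroxystyrenes to quinone methides, and the achiral acid-induced closure of 2-hydroxystilbenes to 2-aryl-2,3-dihydrobenzofurans; what is new is that the proton transfer to carbon, not the C–O bond formation, has to be enantiodetermining. The one ring that closes (O1–C2) is 5-endo-trig only on paper: C3 is already sp3 when the bond forms, so the closure is a 5-exo-trig attack on the exocyclic C2=C1(ring A) bond of the quinone-methide form of 17. C3 is controlled by the catalyst: ring C stands perpendicular to the alkene plane with one OH on each face, the basic site of the catalyst can hold the OH of the face on which its acidic site lies over C3, and the pocket then has to tell ring B from the C2 arm. C2 is controlled by C3: closure puts ring A anti to ring B, and since O1–C2 re-ionises under the conditions, any cis isomer drains into the trans isomer without change at C3. Site selectivity is secured by the substrate: protonation at C2 gives a ring-C-stabilised diaryl cation and protonation of the C6 styryl group gives a ring-D-stabilised cation, but neither has a nucleophile within reach of a viable ring, so both only revert (the former interconverts E- and Z-16, which makes the step convergent in alkene geometry), and high dilution suppresses intermolecular capture. No regiochemical question arises because the two OH groups of ring C are equivalent. The enantiomeric purity requires that capture of 17 outruns loss of H3 and that 18 is not re-opened as far as 16, which low temperature, an apolar solvent and a quench at full conversion should secure.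

Step 12
Reactants: 18 the tetrasilyl ether of step 11
Product: 19 bisisorhapontigenin B, (2S,3S)-3-(3,5-dihydroxyphenyl)-2-(4-hydroxy-3-methoxyphenyl)-6-[(E)-2-(4-hydroxy-3-methoxyphenyl)ethenyl]-2,3-dihydro-1-benzofuran-4-ol
Conditions: TBAF (4.5 equiv), AcOH (5 equiv), THF, 0 °C, Ar, dark
Reagents that add atoms: none
Why: Fluoride cleavage of the four aryl silyl ethers, buffered with acetic acid so that no ring-A phenoxide persists that could expel O1 (retro-oxa-Michael opening). Neither stereocentre is touched, and the methyl ethers and the stilbene are inert.

## Compound list

1 | 3,5-dihydroxybenzyl alcohol | OCc1cc(O)cc(O)c1 | starting material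
2 | [3,5-bis(methoxymethoxy)phenyl]methanol | OCc1cc(OCOC)cc(OCOC)c1 | intermediate
3 | 3,5-dihydroxybenzaldehyde | O=Cc1cc(O)cc(O)c1 | starting material
4 | 3,5-bis(tert-butyldimethylsilyloxy)benzaldehyde | O=Cc1cc(O[Si](C)(C)C(C)(C)C)cc(O[Si](C)(C)C(C)(C)C)c1 | intermediate
5 | lithium [4-lithio-3,5-bis(methoxymethoxy)phenyl]methanolate | [Li]OCc1cc(OCOC)c([Li])c(OCOC)c1 | intermediate
6 | [3,5-bis(TBSO)phenyl][4-(hydroxymethyl)-2,6-bis(methoxymethoxy)phenyl]methanol (racemic) | OCc1cc(OCOC)c(C(O)c2cc(O[Si](C)(C)C(C)(C)C)cc(O[Si](C)(C)C(C)(C)C)c2)c(OCOC)c1 | intermediate
7 | 4-[3,5-bis(TBSO)benzoyl]-3,5-bis(methoxymethoxy)benzaldehyde | O=Cc1cc(OCOC)c(C(=O)c2cc(O[Si](C)(C)C(C)(C)C)cc(O[Si](C)(C)C(C)(C)C)c2)c(OCOC)c1 | intermediate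
8 | vanillin | COc1cc(C=O)ccc1O | starting material
9 | 4-(TBSO)-3-methoxybenzaldehyde | COc1cc(C=O)ccc1O[Si](C)(C)C(C)(C)C | intermediate
10 | [4-(TBSO)-3-methoxyphenyl]methanol | COc1cc(CO)ccc1O[Si](C)(C)C(C)(C)C | intermediate
11 | 4-(TBSO)-3-methoxybenzyl chloride | COc1cc(CCl)ccc1O[Si](C)(C)C(C)(C)C | intermediate
12 | 4-(TBSO)-3-methoxybenzylmagnesium chloride | COc1cc(C[Mg]Cl)ccc1O[Si](C)(C)C(C)(C)C | intermediate
13 | diol from double Grignard addition (mixture of diastereomers) | COc1cc(CC(O)c2cc(OCOC)c(C(O)(Cc3ccc(O[Si](C)(C)C(C)(C)C)c(OC)c3)c3cc(O[Si](C)(C)C(C)(C)C)cc(O[Si](C)(C)C(C)(C)C)c3)c(OCOC)c2)ccc1O[Si](C)(C)C(C)(C)C | intermediate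
14 | bis-MOM, tetra-TBS triarylethylene–stilbene (E styryl; E/Z at triaryl alkene) | COc1cc(/C=C/c2cc(OCOC)c(C(=Cc3ccc(O[Si](C)(C)C(C)(C)C)c(OC)c3)c3cc(O[Si](C)(C)C(C)(C)C)cc(O[Si](C)(C)C(C)(C)C)c3)c(OCOC)c2)ccc1O[Si](C)(C)C(C)(C)C | intermediate
15 | bis(trimethylsilyl) ether corresponding to 14 | COc1cc(/C=C/c2cc(O[Si](C)(C)C)c(C(=Cc3ccc(O[Si](C)(C)C(C)(C)C)c(OC)c3)c3cc(O[Si](C)(C)C(C)(C)C)cc(O[Si](C)(C)C(C)(C)C)c3)c(O[Si](C)(C)C)c2)ccc1O[Si](C)(C)C(C)(C)C | intermediate
16 | free resorcinol, achiral isomer of 18 (E styryl; E/Z at triaryl alkene) | COc1cc(/C=C/c2cc(O)c(C(=Cc3ccc(O[Si](C)(C)C(C)(C)C)c(OC)c3)c3cc(O[Si](C)(C)C(C)(C)C)cc(O[Si](C)(C)C(C)(C)C)c3)c(O)c2)ccc1O[Si](C)(C)C(C)(C)C | intermediate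
17 | (S)-configured ring-A-stabilised benzylic cation (cation of the ion pair with the IDPi anion) | COc1cc(/C=C/c2cc(O)c([C@@H]([CH+]c3ccc(O[Si](C)(C)C(C)(C)C)c(OC)c3)c3cc(O[Si](C)(C)C(C)(C)C)cc(O[Si](C)(C)C(C)(C)C)c3)c(O)c2)ccc1O[Si](C)(C)C(C)(C)C | intermediate
18 | (2S,3S)-tetra-TBS ether of bisisorhapontigenin B (free 4-OH) | COc1cc(/C=C/c2cc(O)c3c(c2)O[C@H](c2ccc(O[Si](C)(C)C(C)(C)C)c(OC)c2)[C@H]3c2cc(O[Si](C)(C)C(C)(C)C)cc(O[Si](C)(C)C(C)(C)C)c2)ccc1O[Si](C)(C)C(C)(C)C | intermediate
19 | bisisorhapontigenin B, (2S,3S) | COc1cc(/C=C/c2cc(O)c3c(c2)O[C@H](c2ccc(O)c(OC)c2)[C@H]3c2cc(O)cc(O)c2)ccc1O | target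

## Step count and least certain steps

Total step count: 12. Longest linear sequence: 8 (steps 1, 3, 4, 8, 9, 10, 11, 12; the branch from vanillin, steps 5, 6, 7, 8–12, is equally long).

**Step 11 (key step, new method).** The ring closure itself should be reliable; the risk lies in the enantioselectivity.
- Facial discrimination in the proton transfer to C3 may be poor, because rings B and C are of similar size and the E and Z isomers may prefer opposite faces.
- The ee may erode through re-opening of the ring and loss of H3.
- Acid-induced silyl migration to the free phenols and slow intermolecular alkylation are further possibilities.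

The fallback uses two known reaction types, sets out from 16 and returns at 18. A chiral phosphoric acid with a Hantzsch ester effects the transfer hydrogenation known for 2-(1-arylvinyl)phenols: protonation at C2 to the o-quinone methide, then enantioselective hydride delivery to C3. This gives the (S)-triarylethane F1. The styryl alkene cannot form such an intermediate and stays. DDQ (CH2Cl2, 0 °C, 4 Å MS) then abstracts hydride from the electron-rich ring-A benzylic CH2 of F1, and a neighbouring ring-C phenol traps the cation under control by C3. This is the biomimetic quinone-methide closure and gives 18.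

**Step 10.** The most likely failures are premature, racemic ring closure of 16 during hydrolysis or chromatography, since 16 is built to cyclise under acid, and incomplete cleavage at the hindered ortho positions. The fallback sets out from 15 and returns at 18, and 16 is never isolated. The bis-TMS ether 15 is freed from salts by anhydrous filtration and taken directly into the chiral-acid medium of step 11 with 2-propanol (2–3 equiv). The acid-catalysed alcoholysis of the aryl TMS ethers then liberates the phenols in the presence of the chiral acid only.

**Step 8.** The addition may stall at the di-ortho-substituted ketone after the aldehyde has reacted. Wurtz coupling may occur during formation of the electron-rich benzylic Grignard reagent, and the benzyl nucleophile may attack through its ortho position.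

The fallback sets out from 7 and returns at 14, bypassing 13 and step 9.
1. Both carbonyl groups are methylenated with the small ylide Ph3P=CH2 (Wittig reaction) to give the vinyl/1,1-diarylethylene compound F2.
2. Purchased 4-iodo-2-methoxyphenol F3 is silylated to the aryl iodide F4.
3. A two-directional Heck arylation of F2 with two equivalents of F4 (Pd(OAc)2, P(o-tol)3, Et3N, DMF, 90 °C) installs rings A and D at the two terminal CH2 groups.

**Step 3.** Metalation may be incomplete or misdirected, because the lithium alkoxide aggregates, may be poorly soluble, and is itself a weak director to the positions next to CH2OLi. The fallback sets out from 1 and returns at 6, with the site fixed by a halogen instead of by direction.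
1. Iodination of 1 with I2/NaHCO3 in water, which attacks resorcinols between the two OH groups, gives 5-(hydroxymethyl)-2-iodobenzene-1,3-diol F5.
2. Bis-MOM protection as in step 1 gives the iodide F6.
3. Iodine–magnesium exchange with iPrMgCl·LiCl (2.1 equiv, the first for the alcohol, −20 °C) and addition to 4 give 6.

## Further compounds

F1 | step 11 | 2-{(1S)-1-[3,5-bis(TBSO)phenyl]-2-[4-(TBSO)-3-methoxyphenyl]ethyl}-5-{(E)-2-[4-(TBSO)-3-methoxyphenyl]ethenyl}benzene-1,3-diol | COc1cc(/C=C/c2cc(O)c([C@@H](Cc3ccc(O[Si](C)(C)C(C)(C)C)c(OC)c3)c3cc(O[Si](C)(C)C(C)(C)C)cc(O[Si](C)(C)C(C)(C)C)c3)c(O)c2)ccc1O[Si](C)(C)C(C)(C)C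
F0 | step 10 | none | none
F2 | step 8 | 2-{1-[3,5-bis(TBSO)phenyl]ethenyl}-5-ethenyl-1,3-bis(methoxymethoxy)benzene | C=Cc1cc(OCOC)c(C(=C)c2cc(O[Si](C)(C)C(C)(C)C)cc(O[Si](C)(C)C(C)(C)C)c2)c(OCOC)c1
F3 | step 8 | 4-iodo-2-methoxyphenol | COc1cc(I)ccc1O
F4 | step 8 | tert-butyl(4-iodo-2-methoxyphenoxy)dimethylsilane | COc1cc(I)ccc1O[Si](C)(C)C(C)(C)C
F5 | step 3 | 5-(hydroxymethyl)-2-iodobenzene-1,3-diol | OCc1cc(O)c(I)c(O)c1
F6 | step 3 | [4-iodo-3,5-bis(methoxymethoxy)phenyl]methanol | OCc1cc(OCOC)c(I)c(OCOC)c1
A1 | alternative 1 | isorhapontigenin | COc1cc(/C=C/c2cc(O)cc(O)c2)ccc1O
A2 | alternative 1 | racemic p-quinone methide from coupling at the carbon between the two OH groups | COC1=CC(=CC(c2cc(O)cc(O)c2)c2c(O)cc(/C=C/c3ccc(O)c(OC)c3)cc2O)C=CC1=O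
A3 | alternative 2 | [4-bromo-2-{[4-(TBSO)-3-methoxybenzyl]oxy}-6-(methoxymethoxy)phenyl][3,5-bis(TBSO)phenyl]diazomethane | COc1cc(COc2cc(Br)cc(OCOC)c2C(=[N+]=[N-])c2cc(O[Si](C)(C)C(C)(C)C)cc(O[Si](C)(C)C(C)(C)C)c2)ccc1O[Si](C)(C)C(C)(C)C
A4 | alternative 3 | 6-bromo-3-[3,5-bis(TBSO)phenyl]-2-[4-(TBSO)-3-methoxyphenyl]-1-benzofuran-4-ol | COc1cc(-c2oc3cc(Br)cc(O)c3c2-c2cc(O[Si](C)(C)C(C)(C)C)cc(O[Si](C)(C)C(C)(C)C)c2)ccc1O[Si](C)(C)C(C)(C)C
A5 | alternative 3 | (2R,3S)-cis-6-bromo-3-[3,5-bis(TBSO)phenyl]-2-[4-(TBSO)-3-methoxyphenyl]-2,3-dihydro-1-benzofuran-4-ol | Brc1cc(O)c2c(c1)O[C@@H](c1ccc(O[Si](C)(C)C(C)(C)C)c(OC)c1)[C@H]2c1cc(O[Si](C)(C)C(C)(C)C)cc(O[Si](C)(C)C(C)(C)C)c1
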